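**Plan**
- Retrosynthetic cuts, in order: C16=C17 (Mannich elimination), C7–C8 (closure of the ten-membered ring), C12–C13 (conjugate addition to a silyloxycyclopentenone), C9–C11 (vinyl addition), then the C5–C10 bond of ring A, which is traced back to a C5–C9 bond of a cycloheptane, i.e. to eucarvone.
- Enabling feature: the array C9(=O)–C10(CH3, quaternary)–C1(O) on ring A (C1–C5, C10) is the retron of a 2,3-epoxy silyl ether semipinacol shift. In the seven-membered precursor (C9, C10, C1–C5) C5 migrates from the carbinol carbon C9 to the epoxide carbon C10, so the ring contracts to the cyclohexane and C9 leaves the ring as the aldehyde. All ten carbons come from eucarvone.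
- Forward order: eucarvone → C3 oxygen → C5 allyl → C9 carbinol and C10–C1 epoxide → ring contraction to ring A → C1 inverted and C3 acetate installed together (oxidation, Evans–Tishchenko) → C9 vinyl ketone → zinc homoenolate addition to the cyclopentenone with Mannich trapping (five-membered ring, C17) → Nozaki–Hiyama–Kishi closure of the ten-membered ring → methylene unveiled last.
- Stereochemistry: C3 by catalyst control; C5 by alkylation anti to C3–OTBS; C9 and the epoxide by substrate control; C10 by stereospecific anti migration; C1 (delivered cis to C9 by the shift) by C3–OH-directed hydride delivery; C13 by anti addition to the (S)-enone; C7 in the macrocyclization.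

Key step: step 8

Remark: atom numbers C1–C20 are those of the 8,9-seco-ent-kaurane skeleton of the target (ring A = C1–C5, C10; C9 chain ketone; C7 carbinol; C15 ring ketone; C16=C17 methylene). β is the face of ring A carrying the C3 oxygen and C9; α is the face carrying the C10 methyl and the C5 side chain.
Assumption: eucarvone (1) is taken as a purchasable monoterpene ketone (otherwise two steps from carvone through its hydrobromide).

**Step 1**
Reactants: 1 eucarvone
Product: 2 (4S,5R)-4,5-epoxy-2,6,6-trimethylcyclohept-2-en-1-one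
Conditions: (S,S)-N,N′-bis(3,5-di-tert-butylsalicylidene)-1,2-cyclohexanediaminomanganese chloride [(salen)MnCl, 5 mol %], 4-phenylpyridine N-oxide, NaOCl (aq), CH2Cl2, 0 °C
Reagents that add atoms: sodium hypochlorite, [Na+].[O-]Cl
Why: Jacobsen–Katsuki epoxidation of the distal cis-disubstituted conjugated alkene (C2=C3, flanked by a vinyl group and the quaternary C4 as in 2,2-dimethylchromenes) should be selective over the electron-poor enone alkene, and the (S,S) ligand is expected to set C3 (the enantiomeric catalyst would be used if the sense proved opposite).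

**Step 2**
Reactants: 2 epoxy enone
Product: 3 (S)-5-hydroxy-2,6,6-trimethylcyclohept-2-en-1-one
Conditions: Pd2(dba)3·CHCl3 (2.5 mol %), n-Bu3P, HCO2H, Et3N, 1,4-dioxane, 23 °C
Reagents that add atoms: none
Why: palladium-catalysed formate hydrogenolysis of the alkenyl oxirane: zerovalent palladium ionizes the allylic C2–O bond and hydride is delivered to C2, so the conjugated enone is kept and the C3–O bond with its configuration is untouched.

**Step 3**
Reactants: 3 hydroxy enone
Product: 4 (S)-5-(tert-butyldimethylsilyloxy)-2,6,6-trimethylcyclohept-2-en-1-one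
Conditions: TBSOTf, 2,6-lutidine, CH2Cl2, −78 °C
Reagents that add atoms: tert-butyldimethylsilyl trifluoromethanesulfonate, CC(C)(C)[Si](C)(C)OS(=O)(=O)C(F)(F)F
Why: standard silylation of a hindered secondary alcohol gives a bulky, base-stable group at C3 that later directs the alkylation.

**Step 4**
Reactants: 4 silyl ether
Product: 5 (5S,7R)-7-allyl-5-(tert-butyldimethylsilyloxy)-2,6,6-trimethylcyclohept-2-en-1-one
Conditions: LiN(i-Pr)2, THF, −78 °C; allyl bromide, DMPU, −78 → −20 °C
Reagents that add atoms: allyl bromide, C=CCBr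
Why: kinetic deprotonation at the only α′ position (C5) gives the cross-conjugated enolate, whose alkylation should occur anti to the C3 silyloxy group across the gem-dimethyl carbon and so set C5 (allyl trans to OTBS).

**Step 5**
Reactants: 5 allyl enone
Product: 6 (1R,5S,7R)-7-allyl-5-(tert-butyldimethylsilyloxy)-2,6,6-trimethylcyclohept-2-en-1-ol
Conditions: i-Bu2AlH, toluene, −78 °C
Reagents that add atoms: none
Why: 1,2-reduction of the enone from the face opposite the adjacent C5 allyl group should give the C9 alcohol cis to the allyl group.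

**Step 6**
Reactants: 6 allylic alcohol
Product: 7 triethylsilyl ether of 6
Conditions: Et3SiCl, imidazole, DMF, 0 → 23 °C
Reagents that add atoms: chlorotriethylsilane, CC[Si](Cl)(CC)CC
Why: silylation installs the bulky allylic group that steers the epoxidation and later supplies the oxygen push and the migrating silyl group in the rearrangement.

**Step 7**
Reactants: 7 allylic silyl ether
Product: 8 trans-2,3-epoxy silyl ether
Conditions: mCPBA, NaHCO3, CH2Cl2, 0 °C
Reagents that add atoms: 3-chloroperoxybenzoic acid, OOC(=O)c1cccc(Cl)c1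
Why: Prilezhaev epoxidation is chemoselective for the trisubstituted C10=C1 alkene over the terminal allyl alkene and should occur anti to the allylic OTES group and the C5 allyl group, which sets the epoxide carbons C10 and C1.

**Step 8**
Reactants: 8 trans-2,3-epoxy silyl ether
Product: 9 ring A aldehyde
Conditions: MeAl(OAr)2 (Ar = 4-bromo-2,6-di-tert-butylphenyl, 20 mol %), CH2Cl2, −78 → −20 °C
Reagents that add atoms: none
Why: Semipinacol rearrangement of a 2,3-epoxy silyl ether: the bulky aluminium Lewis acid binds the epoxide oxygen, the C10–O bond at the tertiary carbon lengthens, and the ring bond C9–C5 shifts to C10 while the C9 silyloxy oxygen forms a silyl oxocarbenium ion that passes its silyl group to the aluminium alkoxide at C1 and frees the catalyst. The closest known reactions are the stereospecific Lewis acid rearrangements of epoxy silyl ethers to β-silyloxy aldehydes and the ring contractions of trans-2,3-epoxycycloalkanol derivatives. No ring is closed by cyclization: the cycloheptane contracts by one atom to the cyclohexane ring A through a 1,2-shift in which C5 bridges C9 and C10, and C9 is expelled as the formyl group. C10 is set by inversion (C5 enters anti to the departing epoxide oxygen), C5 migrates with retention and C1 keeps the epoxide configuration, so CHO and C1–O emerge cis. The selectivity needed is C5 migration over hydride shift, silyloxy participation and a Meinwald shift from C1. In the trans isomer the C9 hydrogen is syn to the epoxide oxygen and cannot shift, the conformer with the OTES group pseudo-equatorial places the C9–C5 bond anti-periplanar to C10–O, and the oxygen push from C9 favours this shift over one from C1.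

**Step 9**
Reactants: 9 ring A aldehyde
Product: 11 diol (C9 epimers), via triethylsilyl-protected vinyl carbinol 10 (not isolated)
Conditions: CH2=CHMgBr, THF, −78 °C; NH4Cl (aq); then PPTS, MeOH, 23 °C
Reagents that add atoms: vinylmagnesium bromide, C=C[Mg]Br
Why: Grignard addition to the non-enolizable neopentyl aldehyde gives the C9 carbinol as an inconsequential epimer mixture, and mild acidic methanolysis removes the triethylsilyl group from C1 while the more robust TBS ether at C3 stays.

**Step 10**
Reactants: 11 diol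
Product: 12 ring A diketone
Conditions: Dess–Martin periodinane, NaHCO3, CH2Cl2, 0 → 23 °C
Reagents that add atoms: none
Why: Dess–Martin oxidation of both secondary alcohols gives the C9 vinyl ketone and erases the C1 centre that the ring contraction delivered cis to C9; the 2,2-disubstituted 1,3-diketone cannot enolize between its carbonyls.

**Step 11**
Reactants: 12 ring A diketone
Product: 13 β-hydroxy ketone
Conditions: HF·pyridine, pyridine, THF, 0 → 23 °C
Reagents that add atoms: none
Why: fluoride cleavage of the TBS ether under buffered, mildly acidic conditions frees C3–OH without base-induced loss of water from the β-hydroxy ketone.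

**Step 12**
Reactants: 13 β-hydroxy ketone
Product: 14 C3 acetate C1 alcohol
Conditions: SmI2 (30 mol %, premixed with MeCHO), MeCHO (10 equiv), THF, −10 °C
Reagents that add atoms: acetaldehyde, CC=O
Why: Evans–Tishchenko reduction: the C3 hemiacetal of acetaldehyde, held with the C1 ketone on trivalent samarium, delivers hydride intramolecularly to the β face of C1, which should give the 1,3-anti diol monoester (α C1–OH and C3 acetate in one operation) and leaves the C9 ketone, which has no β-hydroxyl, untouched.

**Step 13**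
Reactants: 14 C3 acetate C1 alcohol
Product: 15 C1 triethylsilyl ether
Conditions: Et3SiOTf, 2,6-lutidine, CH2Cl2, −78 °C
Reagents that add atoms: triethylsilyl trifluoromethanesulfonate, CC[Si](CC)(CC)OS(=O)(=O)C(F)(F)F
Why: silylation protects C1–OH of the β-hydroxy ketone against retro-aldol cleavage and against protonolysis of the organozinc reagent; the C9 ketone has no enolizable hydrogen at this stage.

**Step 14**
Reactants: 15 vinyl ketone
Product: 17 β-iodoethyl ketone, via β-iodo trimethylsilyl enol ether 16 (not isolated)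
Conditions: Me3SiI, CH2Cl2, −78 °C; then NaHCO3 (aq)
Reagents that add atoms: iodotrimethylsilane, C[Si](C)(C)I
Why: conjugate addition of iodotrimethylsilane to the vinyl ketone and hydrolysis of the silyl enol ether on work-up is a known hydroiodination of enones, and the low temperature should spare the acetate and the silyl ether.

**Step 15**
Reactants: 17 β-iodoethyl ketone; 18 (S)-4-(tert-butyldimethylsilyloxy)cyclopent-2-en-1-one
Product: 21 Mannich base, via alkylzinc iodide 19 (not isolated), via trimethylsilyl enol ether 20 (not isolated)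
Conditions: Zn dust (activated), LiCl, THF, 23 °C; then 18, CuBr·SMe2 (10 mol %), Me3SiCl, DMPU, −30 → 0 °C; then CH2=NMe2+ I−, CH2Cl2, 0 → 23 °C; NaHCO3 (aq)
Reagents that add atoms: Eschenmoser's salt (N,N-dimethylmethyleneiminium iodide), C=[N+](C)C.[I-]
Why: zinc insertion gives the zinc homoenolate of the C9 ketone, whose copper-catalysed, chlorosilane-accelerated conjugate addition to the enone occurs anti to the silyloxy group and sets C13, and the regiodefined silyl enol ether is aminomethylated at C16 by the iminium salt (Mannich reaction; the C16 configuration is inconsequential).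

**Step 16**
Reactants: 21 Mannich base
Product: 22 4-substituted cyclopentenone
Conditions: DBU, CH2Cl2, 0 °C
Reagents that add atoms: none
Why: E1cB elimination of the β-silyloxy group from the cyclopentanone gives the C8=C14 enone (net transposition of the enone), and short contact at 0 °C should limit epimerization at the γ-carbon C13 and loss of dimethylamine.

**Step 17**
Reactants: 22 4-substituted cyclopentenone
Product: 23 2-iodoenone
Conditions: I2, pyridine, CH2Cl2, 0 → 23 °C
Reagents that add atoms: iodine, II
Why: α-iodination of the enone by pyridine conjugate addition, iodination of the enolate and elimination places iodine at C8.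

**Step 18**
Reactants: 23 2-iodoenone
Product: 24 C7 aldehyde
Conditions: OsO4 (2 mol %), NaIO4, 2,6-lutidine, 1,4-dioxane/H2O (3:1), 23 °C
Reagents that add atoms: osmium tetroxide, O=[Os](=O)(=O)=O; sodium periodate, [Na+].[O-]I(=O)(=O)=O
Why: Lemieux–Johnson cleavage of the only electron-rich alkene (the terminal allyl group) gives the C7 aldehyde, the electron-poor trisubstituted iodoenone alkene being much less reactive.

**Step 19**
Reactants: 24 C7 aldehyde
Product: 25 ten-membered allylic alcohol
Conditions: CrCl2 (6 equiv), NiCl2 (1 mol %), DMSO, 2 mM, 23 °C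
Reagents that add atoms: none
Why: intramolecular Nozaki–Hiyama–Kishi reaction: zerovalent nickel inserts into the C8–I bond, transmetalation gives the alkenylchromium species, which adds to the aldehyde chemoselectively over the ketones and closes the ten-membered ring; the C7 configuration should follow from attack on the aldehyde face exposed when the C5–C6–C7 chain lies extended on ring A, and it is the least secure stereocentre of the route.

**Step 20**
Reactants: 25 ten-membered allylic alcohol
Product: 26 amino diol
Conditions: HF·pyridine, pyridine, THF, 0 °C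
Reagents that add atoms: none
Why: buffered fluoride cleavage of the triethylsilyl ether should leave the acetate, the allylic alcohol and the β-amino ketone intact.

**Step 21**
Reactants: 26 amino diol
Product: 28 target CNP0223751.1, via trimethylammonium iodide 27 (not isolated)
Conditions: MeI, CH2Cl2, 23 °C; then NaHCO3 (aq), 23 °C
Reagents that add atoms: none
Why: quaternization of the tertiary amine and E1cB elimination of trimethylamine from the β-ammonio ketone (Mannich-base methylenation) unveils the C16=C17 methylene of the cross-conjugated dienone as the last operation, the free hydroxyls being inert to iodomethane without strong base.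

**Compound list**
1 | eucarvone (2,6,6-trimethylcyclohepta-2,4-dien-1-one) | CC1=CC=CC(C)(C)CC1=O | starting material
2 | (4S,5R)-4,5-epoxy-2,6,6-trimethylcyclohept-2-en-1-one | O=C1C(C)=C[C@@H]2O[C@@H]2C(C)(C)C1 | intermediate
3 | (S)-5-hydroxy-2,6,6-trimethylcyclohept-2-en-1-one | O=C1C(C)=CC[C@H](O)C(C)(C)C1 | intermediate
4 | (S)-5-(tert-butyldimethylsilyloxy)-2,6,6-trimethylcyclohept-2-en-1-one | O=C1C(C)=CC[C@H](O[Si](C)(C)C(C)(C)C)C(C)(C)C1 | intermediate
5 | (5S,7R)-7-allyl-5-(tert-butyldimethylsilyloxy)-2,6,6-trimethylcyclohept-2-en-1-one (allyl trans to OTBS) | O=C1C(C)=CC[C@H](O[Si](C)(C)C(C)(C)C)C(C)(C)[C@H]1CC=C | intermediate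
6 | (1R,5S,7R)-7-allyl-5-(tert-butyldimethylsilyloxy)-2,6,6-trimethylcyclohept-2-en-1-ol (OH cis to allyl) | O[C@H]1C(C)=CC[C@H](O[Si](C)(C)C(C)(C)C)C(C)(C)[C@H]1CC=C | intermediate
7 | triethylsilyl ether of 6 | CC[Si](CC)(CC)O[C@H]1C(C)=CC[C@H](O[Si](C)(C)C(C)(C)C)C(C)(C)[C@H]1CC=C | intermediate
8 | 2,3-epoxide of 7 (epoxide oxygen trans to OTES and allyl, cis to OTBS) | CC[Si](CC)(CC)O[C@H]1[C@]2(C)O[C@@H]2C[C@H](O[Si](C)(C)C(C)(C)C)C(C)(C)[C@H]1CC=C | intermediate
9 | (1S,2R,4S,6R)-2-allyl-4-(tert-butyldimethylsilyloxy)-1,3,3-trimethyl-6-(triethylsilyloxy)cyclohexane-1-carbaldehyde (ring A; CHO, OTES and OTBS on the β face) | O=C[C@@]1(C)[C@H](CC=C)C(C)(C)[C@@H](O[Si](C)(C)C(C)(C)C)C[C@H]1O[Si](CC)(CC)CC | intermediate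
10 | vinyl carbinol of 9 with C1–OTES (C9 epimers) | C=CC(O)[C@@]1(C)[C@H](CC=C)C(C)(C)[C@@H](O[Si](C)(C)C(C)(C)C)C[C@H]1O[Si](CC)(CC)CC | intermediate
11 | ring A diol: C9 vinyl carbinol (epimers), C1 β-OH, C3 β-OTBS, C5 α-allyl | C=CC(O)[C@@]1(C)[C@H](CC=C)C(C)(C)[C@@H](O[Si](C)(C)C(C)(C)C)C[C@H]1O | intermediate
12 | ring A diketone: C1 ketone, C9 vinyl ketone, C3 β-OTBS, C5 α-allyl | C=CC(=O)[C@@]1(C)[C@H](CC=C)C(C)(C)[C@@H](O[Si](C)(C)C(C)(C)C)CC1=O | intermediate
13 | C3 β-hydroxy analogue of 12 | C=CC(=O)[C@@]1(C)[C@H](CC=C)C(C)(C)[C@@H](O)CC1=O | intermediate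
14 | ring A vinyl ketone with C3 β-OAc and C1 α-OH | C=CC(=O)[C@@]1(C)[C@H](CC=C)C(C)(C)[C@@H](OC(C)=O)C[C@@H]1O | intermediate
15 | C1 triethylsilyl ether of 14 | C=CC(=O)[C@@]1(C)[C@H](CC=C)C(C)(C)[C@@H](OC(C)=O)C[C@@H]1O[Si](CC)(CC)CC | intermediate
16 | β-iodo trimethylsilyl enol ether from 15 | ICC=C(O[Si](C)(C)C)[C@@]1(C)[C@H](CC=C)C(C)(C)[C@@H](OC(C)=O)C[C@@H]1O[Si](CC)(CC)CC | intermediate
17 | β-iodoethyl ketone (C12 iodide) | ICCC(=O)[C@@]1(C)[C@H](CC=C)C(C)(C)[C@@H](OC(C)=O)C[C@@H]1O[Si](CC)(CC)CC | intermediate
18 | (S)-4-(tert-butyldimethylsilyloxy)cyclopent-2-en-1-one | O=C1C=C[C@@H](O[Si](C)(C)C(C)(C)C)C1 | starting material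
19 | alkylzinc iodide (zinc homoenolate) from 17 | I[Zn]CCC(=O)[C@@]1(C)[C@H](CC=C)C(C)(C)[C@@H](OC(C)=O)C[C@@H]1O[Si](CC)(CC)CC | intermediate
20 | trimethylsilyl enol ether of the conjugate adduct (C12 trans to OTBS) | C1=C(O[Si](C)(C)C)C[C@H](O[Si](C)(C)C(C)(C)C)[C@H]1CCC(=O)[C@@]1(C)[C@H](CC=C)C(C)(C)[C@@H](OC(C)=O)C[C@@H]1O[Si](CC)(CC)CC | intermediate
21 | Mannich base: 2-(dimethylaminomethyl)-3-alkyl-4-silyloxycyclopentanone (C16 epimers) | CN(C)CC1C(=O)C[C@H](O[Si](C)(C)C(C)(C)C)[C@H]1CCC(=O)[C@@]1(C)[C@H](CC=C)C(C)(C)[C@@H](OC(C)=O)C[C@@H]1O[Si](CC)(CC)CC | intermediate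
22 | 4-alkyl-5-(dimethylaminomethyl)cyclopent-2-enone (C13 R, C16 epimers) | CN(C)CC1C(=O)C=C[C@H]1CCC(=O)[C@@]1(C)[C@H](CC=C)C(C)(C)[C@@H](OC(C)=O)C[C@@H]1O[Si](CC)(CC)CC | intermediate
23 | 2-iodo derivative of 22 (iodine at C8) | CN(C)CC1C(=O)C(I)=C[C@H]1CCC(=O)[C@@]1(C)[C@H](CC=C)C(C)(C)[C@@H](OC(C)=O)C[C@@H]1O[Si](CC)(CC)CC | intermediate
24 | C7 aldehyde of 23 | CN(C)CC1C(=O)C(I)=C[C@H]1CCC(=O)[C@@]1(C)[C@H](CC=O)C(C)(C)[C@@H](OC(C)=O)C[C@@H]1O[Si](CC)(CC)CC | intermediate
25 | macrocyclic (7R)-allylic alcohol with C1–OTES and C16–CH2NMe2 | CN(C)CC1C(=O)C2=C[C@H]1CCC(=O)[C@@]1(C)[C@H](C[C@H]2O)C(C)(C)[C@@H](OC(C)=O)C[C@@H]1O[Si](CC)(CC)CC | intermediate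
26 | C1-desilylated amino diol | CN(C)CC1C(=O)C2=C[C@H]1CCC(=O)[C@@]1(C)[C@H](C[C@H]2O)C(C)(C)[C@@H](OC(C)=O)C[C@@H]1O | intermediate
27 | trimethylammonium iodide of 26 | C[N+](C)(C)CC1C(=O)C2=C[C@H]1CCC(=O)[C@@]1(C)[C@H](C[C@H]2O)C(C)(C)[C@@H](OC(C)=O)C[C@@H]1O.[I-] | intermediate
28 | CNP0223751.1 (3β-acetoxy-1α,7-dihydroxy-8,9-seco-ent-kaura-8(14),16-diene-9,15-dione type) | C=C1C(=O)C2=C[C@H]1CCC(=O)[C@@]1(C)[C@H](C[C@H]2O)C(C)(C)[C@@H](OC(C)=O)C[C@@H]1O | target

**Step count and risks**
Total step count: 21. Longest linear sequence: 21 steps (1 → 28); fragment 18 is purchased.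

Step 8. The C9–C5 bond may fail to reach the anti-periplanar alignment, so that participation of the silyloxy oxygen (epoxide migration) or a hydride shift from C1 outruns the ring contraction. The fallback is a Favorskii ring contraction, which sets out from 5 and comes back at 12. Nucleophilic epoxidation of 5 (H2O2, NaOH, MeOH) anti to the OTBS group gives α,β-epoxy ketone F1. LiCl/CF3CO2H in THF opens it at the tertiary carbon with inversion to chlorohydrin F2, which is protected (dihydropyran, PPTS) as tetrahydropyranyl ether F3. NaOMe in MeOH then forms the α′-enolate at C5, closes the cyclopropanone with inversion at C10 and opens it to ring-contracted methyl ester F4; C5 is reset through the enolate and the C1 oxygen is already α. Reduction with LiAlH4 gives primary alcohol F5 and Dess–Martin oxidation gives aldehyde F6. Vinylmagnesium bromide gives vinyl carbinol F7, PPTS/MeOH removes the acetal to give diol F8, and Dess–Martin oxidation of F8 gives 12.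

Step 15. The β-zincio ketone may be protonated or collapse to the zinc cyclopropanolate before it transfers to copper, and addition to the hindered enone may be slow. The fallback uses no preformed organometallic and sets out from 17 and 18, coming back at 21. A nickel-catalysed reductive conjugate addition [NiCl2(CH3OCH2CH2OCH3), neocuproine, Mn powder, Et3SiCl, DMF] couples the iodide and the enone through an allylnickel intermediate to give triethylsilyl enol ether F9, which is aminomethylated with Eschenmoser's salt as in the main route to give 21.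

Step 19. CrCl2 may reduce, protodeiodinate or dimerize the electron-poor iodoenone before the alkenylchromium species adds to the aldehyde. The fallback masks the enone carbonyl, sets out from 23 and comes back at 26. Silyl triflate-catalysed ketalization of 23 [1,2-bis(trimethylsilyloxy)ethane, Me3SiOTf, CH2Cl2, −78 °C; the tert-alkyl C9 ketone is too hindered to react] gives iodoalkene dioxolane F10. OsO4/NaIO4 cleavage gives aldehyde F11, and the CrCl2/NiCl2 ring closure of this ordinary alkenyl iodide gives macrocyclic ketal F12. Aqueous HCl in THF then removes the dioxolane and the triethylsilyl ether together to give 26.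

**Further compounds**
F1 | step 8 | α,β-epoxy ketone from 5 (epoxide trans to OTBS) | O=C1[C@@]2(C)O[C@H]2C[C@H](O[Si](C)(C)C(C)(C)C)C(C)(C)[C@H]1CC=C
F2 | step 8 | chlorohydrin (C10–Cl, C1 α-OH) | O=C1[C@](C)(Cl)[C@@H](O)C[C@H](O[Si](C)(C)C(C)(C)C)C(C)(C)[C@H]1CC=C
F3 | step 8 | tetrahydropyranyl ether of F2 (acetal epimers) | O=C1[C@](C)(Cl)[C@@H](OC2CCCCO2)C[C@H](O[Si](C)(C)C(C)(C)C)C(C)(C)[C@H]1CC=C
F4 | step 8 | ring-contracted methyl ester (C1 α-OTHP) | COC(=O)[C@@]1(C)[C@H](CC=C)C(C)(C)[C@@H](O[Si](C)(C)C(C)(C)C)C[C@@H]1OC1CCCCO1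
F5 | step 8 | primary alcohol from F4 | OC[C@@]1(C)[C@H](CC=C)C(C)(C)[C@@H](O[Si](C)(C)C(C)(C)C)C[C@@H]1OC1CCCCO1
F6 | step 8 | aldehyde from F5 (C1 α-OTHP analogue of 9) | O=C[C@@]1(C)[C@H](CC=C)C(C)(C)[C@@H](O[Si](C)(C)C(C)(C)C)C[C@@H]1OC1CCCCO1
F7 | step 8 | vinyl carbinol from F6 (C9 epimers) | C=CC(O)[C@@]1(C)[C@H](CC=C)C(C)(C)[C@@H](O[Si](C)(C)C(C)(C)C)C[C@@H]1OC1CCCCO1
F8 | step 8 | diol, C1 epimer of 11 | C=CC(O)[C@@]1(C)[C@H](CC=C)C(C)(C)[C@@H](O[Si](C)(C)C(C)(C)C)C[C@@H]1O
F9 | step 15 | triethylsilyl enol ether of the conjugate adduct | C1=C(O[Si](CC)(CC)CC)C[C@H](O[Si](C)(C)C(C)(C)C)[C@H]1CCC(=O)[C@@]1(C)[C@H](CC=C)C(C)(C)[C@@H](OC(C)=O)C[C@@H]1O[Si](CC)(CC)CC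
F10 | step 19 | C15 ethylene ketal of 23 | CN(C)CC1C2(OCCO2)C(I)=C[C@H]1CCC(=O)[C@@]1(C)[C@H](CC=C)C(C)(C)[C@@H](OC(C)=O)C[C@@H]1O[Si](CC)(CC)CC
F11 | step 19 | C7 aldehyde of F10 | CN(C)CC1C2(OCCO2)C(I)=C[C@H]1CCC(=O)[C@@]1(C)[C@H](CC=O)C(C)(C)[C@@H](OC(C)=O)C[C@@H]1O[Si](CC)(CC)CC
F12 | step 19 | macrocyclic allylic alcohol with C15 ethylene ketal | CN(C)CC1C3(OCCO3)C2=C[C@H]1CCC(=O)[C@@]1(C)[C@H](C[C@H]2O)C(C)(C)[C@@H](OC(C)=O)C[C@@H]1O[Si](CC)(CC)CC
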